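**Strategy.** Ring A (formyl-bearing) is joined to ring B (phthalide) through two adjacent ring A carbons: one holds the diaryl ether oxygen, the other the ester carbonyl. Cutting both bonds leaves ring A as an aryne and ring B as a catechol cyclic carbonate. The key step re-joins them in one fluoride-triggered operation: the aryne inserts into a carbonate C–O bond, closing the seven-membered dioxepinone ring. It exploits the ortho relation of these two carbons, the nearness of the aldehyde carbon to the lactol oxygen (pre-joined as a CH2–O tether that fixes regiochemistry), and the ring B phenol beside CH2OAc (an acetyl relay). The precursor is an ortho-silyl aryl triflate tethered to the carbonate-bearing phthalide.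

Key step: step 13

Remarks on the chemistry:
- Atom names. The ring A carbons are named by what they carry in the target: the ester carbon (bonded to the depsidone C=O), the methyl carbon, the unsubstituted carbon, the hydroxyl carbon, the formyl carbon and the ether carbon (bonded to the diaryl ether oxygen). The three oxygens on ring B are the phenol oxygen (between CH2OAc and the lactone carbonyl), the ether oxygen (beside the lactol-bearing carbon) and the ester oxygen (beside the CH2OAc-bearing carbon). PMB = 4-methoxybenzyl; DTBMP = 2,6-di-tert-butyl-4-methylpyridine.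
- Assumption on the stereocentre. The lactol carbon is a hemiacetal and can epimerize through the open formyl acid in basic or protic media. It is therefore carried as a configurationally stable acetal, which is racemic from step 11 to compound 20 (drawn without a stereo mark). The enantiomers are separated in step 14, and the last step frees the lactol without breaking a bond at that carbon. The target should be kept cold, neutral and aprotic.
- Atranol (1) and methyl 2,4-dihydroxy-3-methylbenzoate (8) are taken as commercially available.

**Ring A fragment**

Step 1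
Reactants: 1 atranol (2,6-dihydroxy-4-methylbenzaldehyde)
Product: 2 2-hydroxy-6-[(4-methoxybenzyl)oxy]-4-methylbenzaldehyde
Conditions: PMBCl (1.0 equiv), K2CO3 (1.0 equiv), DMF, rt
Reagents that add atoms: 4-methoxybenzyl chloride, COc1ccc(CCl)cc1
Why: Williamson etherification of a symmetric diol should stop at the mono-ether, because the remaining hydroxyl is held in a hydrogen bond to the aldehyde.

Step 2
Reactants: 2 2-hydroxy-6-[(4-methoxybenzyl)oxy]-4-methylbenzaldehyde
Product: 3 3-bromo-2-hydroxy-6-[(4-methoxybenzyl)oxy]-4-methylbenzaldehyde
Conditions: NBS (1.0 equiv), iPr2NH (10 mol %), CH2Cl2, 0 °C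
Reagents that add atoms: N-bromosuccinimide, O=C1CCC(=O)N1Br
Why: Amine-mediated ortho-selective electrophilic bromination of a phenol should deliver bromine to the only free position ortho to the hydroxyl (the future ester carbon of ring A).

Step 3
Reactants: 3 3-bromo-2-hydroxy-6-[(4-methoxybenzyl)oxy]-4-methylbenzaldehyde
Product: 4 2-bromo-6-(hydroxymethyl)-5-[(4-methoxybenzyl)oxy]-3-methylphenol
Conditions: NaBH4, THF/MeOH, 0 °C
Reagents that add atoms: none
Why: Borohydride reduction of the aldehyde should leave the aryl bromide and the PMB ether untouched and gives the CH2OH group that later becomes the tether.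

Step 4
Reactants: 4 2-bromo-6-(hydroxymethyl)-5-[(4-methoxybenzyl)oxy]-3-methylphenol
Product: 7 2-(hydroxymethyl)-3-[(4-methoxybenzyl)oxy]-5-methyl-6-(trimethylsilyl)phenyl trifluoromethanesulfonate, via bis(trimethylsilyl) ether 5 (not isolated), via silyl ether triflate 6 (not isolated)
Conditions: HMDS, THF, 65 °C, then concentrate; n-BuLi, THF, −78 °C; PhNTf2, −78 °C to rt; 1 M HCl, MeOH, 0 °C
Reagents that add atoms: hexamethyldisilazane, C[Si](C)(C)N[Si](C)(C)C; N-phenylbis(trifluoromethanesulfonimide), O=S(=O)(N(c1ccccc1)S(=O)(=O)C(F)(F)F)C(F)(F)F
Why: O-silylation, bromine–lithium exchange, anionic 1,3-silyl shift from oxygen to carbon (retro-Brook rearrangement) and triflation of the resulting phenoxide is the standard route to ortho-silyl aryl triflates, and brief acidic methanolysis should free the primary alcohol only.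

**Ring B fragment**

Step 5
Reactants: 8 methyl 2,4-dihydroxy-3-methylbenzoate
Product: 10 methyl 2,4,5-trihydroxy-3-methylbenzoate, via hydroxyquinone 9 (not isolated)
Conditions: (KSO3)2NO (2.2 equiv), KH2PO4 buffer, H2O/acetone, 0 °C; then Na2S2O4, H2O/EtOAc, N2
Reagents that add atoms: potassium nitrosodisulfonate, [K+].[K+].[O]N(S(=O)(=O)[O-])S(=O)(=O)[O-]
Why: Teuber oxidation of the resorcinol should oxygenate the only activated free position (para to the 2-OH) to the hydroxy-para-quinone, which dithionite reduces to the triol.

Step 6
Reactants: 10 methyl 2,4,5-trihydroxy-3-methylbenzoate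
Product: 11 methyl 6-formyl-2,4,5-trihydroxy-3-methylbenzoate
Conditions: Cl2CHOMe (1.5 equiv), TiCl4 (4 equiv), CH2Cl2, −10 to 0 °C, N2; then 1 M HCl
Reagents that add atoms: dichloromethyl methyl ether, COC(Cl)Cl; water, O
Why: Rieche formylation directed by the titanium phenoxide should place the formyl group ortho to the 5-OH at the single free ring position.

Step 7
Reactants: 11 methyl 6-formyl-2,4,5-trihydroxy-3-methylbenzoate
Product: 12 4,5,7-trihydroxy-6-methylisobenzofuran-1(3H)-one
Conditions: NaBH4, THF/MeOH, 0 °C, N2; then 1 M HCl
Reagents that add atoms: none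
Why: Reduction of the aldehyde gives a benzylic alkoxide that should lactonize onto the neighbouring methyl ester (phthalide formation), which fixes the lactone carbonyl beside the future ring B phenol.

Step 8
Reactants: 12 4,5,7-trihydroxy-6-methylisobenzofuran-1(3H)-one
Product: 13 7-hydroxy-6-methylphthalide whose 4- and 5-oxygens are joined as a cyclic carbonate
Conditions: CDI (1.1 equiv), THF, 0 °C to rt; dilute HCl wash
Reagents that add atoms: 1,1'-carbonyldiimidazole, O=C(n1ccnc1)n1ccnc1
Why: Carbonylation with CDI should close the five-membered carbonate on the catechol pair, while the 7-OH is held back by its hydrogen bond to the lactone carbonyl; this carbonate carbon becomes the depsidone ester carbon.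

Step 9
Reactants: 13 7-hydroxy-6-methylphthalide 4,5-cyclic carbonate
Product: 14 7-acetoxy-6-methylphthalide 4,5-cyclic carbonate
Conditions: Ac2O, pyridine, CH2Cl2, rt
Reagents that add atoms: acetic anhydride, CC(=O)OC(C)=O
Why: Acetylation of the last phenol protects it for the radical step and installs the acetyl group that ends up on the CH2O group of the target.

Step 10
Reactants: 14 7-acetoxy-6-methylphthalide 4,5-cyclic carbonate
Product: 15 (±)-7-acetoxy-3-bromo-6-(bromomethyl)phthalide 4,5-cyclic carbonate
Conditions: NBS (2.2 equiv), AIBN (10 mol %), PhCF3, 85 °C; used crude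
Reagents that add atoms: N-bromosuccinimide, O=C1CCC(=O)N1Br
Why: Wohl–Ziegler bromination should take one hydrogen from each benzylic site (phthalide position 3 and the aryl methyl group), since a second bromination at either site is slowed by the first bromine and all oxygens are acylated.

**Union, key step and end game**

Step 11
Reactants: 15 (±)-7-acetoxy-3-bromo-6-(bromomethyl)phthalide 4,5-cyclic carbonate; 7 2-(hydroxymethyl)-3-[(4-methoxybenzyl)oxy]-5-methyl-6-(trimethylsilyl)phenyl trifluoromethanesulfonate
Product: 16 (±)-7-acetoxy-6-(bromomethyl)phthalide 4,5-cyclic carbonate carrying at position 3 the benzyloxy group of 7 (3-alkoxyphthalide acetal)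
Conditions: DTBMP, 4 Å MS, CH2Cl2, 0 °C to rt
Reagents that add atoms: none
Why: A 3-bromophthalide ionizes to a lactone-stabilized oxocarbenium ion pair and should be captured by the primary alcohol (pseudo-ester acetal formation), while the hindered benzylic bromide does not react with a neutral alcohol; the new acetal centre is racemic.

Step 12
Reactants: 16 (±)-bromomethyl acetal
Product: 17 (±)-6-(acetoxymethyl)-7-hydroxyphthalide 4,5-cyclic carbonate carrying the same benzyloxy acetal at position 3
Conditions: AgOSO2CF3 (1.2 equiv), DTBMP (1.5 equiv), acetone/H2O 10:1, 0 °C to rt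
Reagents that add atoms: water, O
Why: Silver-assisted ionization of the benzylic bromide with anchimeric assistance by the ortho acetoxy group gives a 1,3-dioxanylium ion whose hydrolysis should collapse to the alkyl acetate and the free ring B phenol (acyl migration), the carbonate being unable to take part because its carbonyl points away.

Step 13
Reactants: 17 (±)-6-(acetoxymethyl)-7-hydroxyphthalide 4,5-cyclic carbonate acetal
Product: 20 (±)-tether-bridged depsidone (4-O-PMB galbinic acid whose lactol oxygen is bonded to the reduced formyl carbon of ring A as a CH2–O bridge), via relayed sodium phenoxide 18 (not isolated), via aryne 19 (not isolated)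
Conditions: NaH (1.05 equiv), THF, 0 °C; then CsF (3 equiv), 18-crown-6 (3 equiv), THF (0.005 M), 0 °C to rt; AcOH, 0 °C
Reagents that add atoms: none
Why: Proposed new method: NaH deprotonates the ring B phenol, and two six-membered acyl transfers (acetyl from CH2–O to the phenol oxygen, then the strained catechol carbonate from the ring B ether oxygen onto CH2–O) should move the anion to the ring B ether oxygen (18); CsF then removes SiMe3 with loss of triflate to give aryne 19, the tethered phenoxide adds to the proximal aryne carbon (the ether carbon of ring A), the aryl anion at the ester carbon of ring A attacks the six-membered carbonate carbonyl, and the expelled CH2–O alkoxide takes the acetyl group back from the ring B phenol oxygen. The closest known reactions are the fluoride-mediated annulation of arynes with salicylates to xanthones (phenoxide addition, then intramolecular acyl substitution) and the ring-expanding insertion of arynes into the N–C(=O) bond of cyclic ureas; insertion into a carbonate C–O bond is the new element. Two rings close: the eight-membered dioxocine by 8-exo-dig addition of the phenoxide to the aryne, and the seven-membered dioxepinone by 7-exo-trig acyl substitution. No stereocentre is formed; the racemic acetal centre is carried through and the enantiomers are separated in step 14. Three selectivities are needed: attack at the ether carbon and not the ester carbon of ring A is enforced by the three-atom tether, because addition at the ester carbon would require a meta-bridged ring; only the ring B ether oxygen is etherified, because it alone is freed by the relay and alone reaches the aryne; and the ring B ester oxygen keeps the carbonyl, because its expulsion would give a strained meta-bridged nine-membered ring, so the alkoxide leaves instead. High dilution and the absence of a proton source (NaH instead of a phenol/fluoride pair) should suppress intermolecular capture and protonation of the aryl anion.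

Step 14
Reactants: 20 (±)-tether-bridged depsidone
Product: 21 (S)-tether-bridged depsidone
Conditions: preparative SFC on immobilised amylose tris(3,5-dimethylphenylcarbamate), CO2/iPrOH; configuration assigned by X-ray or ECD
Reagents that add atoms: none
Why: The acetal carbon of 20 is configurationally stable and locked in the bridged ring, so chromatographic resolution on a chiral stationary phase should secure the single (S) configuration of the future lactol carbon.

Step 15
Reactants: 21 (S)-tether-bridged depsidone
Product: 22 galbinic acid
Conditions: DDQ (2.5 equiv), CH2Cl2/pH 7 phosphate buffer 10:1, 0 °C to rt; ascorbate quench, cold work-up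
Reagents that add atoms: water, O
Why: DDQ oxidation by benzylic hydride abstraction should cleave the PMB ether and convert the electron-rich CH2–O bridge on ring A into an oxocarbenium ion that water opens to the ring A aldehyde and the free lactol, with the lactol C–O bonds untouched so that the (S) centre is retained.

**Compound list**

1 | atranol (2,6-dihydroxy-4-methylbenzaldehyde) | Cc1cc(O)c(C=O)c(O)c1 | starting material
2 | 2-hydroxy-6-[(4-methoxybenzyl)oxy]-4-methylbenzaldehyde | Cc1cc(O)c(C=O)c(OCc2ccc(OC)cc2)c1 | intermediate
3 | 3-bromo-2-hydroxy-6-[(4-methoxybenzyl)oxy]-4-methylbenzaldehyde | Cc1cc(OCc2ccc(OC)cc2)c(C=O)c(O)c1Br | intermediate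
4 | 2-bromo-6-(hydroxymethyl)-5-[(4-methoxybenzyl)oxy]-3-methylphenol | Cc1cc(OCc2ccc(OC)cc2)c(CO)c(O)c1Br | intermediate
5 | bis(trimethylsilyl) ether of 4 | Cc1cc(OCc2ccc(OC)cc2)c(CO[Si](C)(C)C)c(O[Si](C)(C)C)c1Br | intermediate
6 | trimethylsilyl ether of 7 | Cc1cc(OCc2ccc(OC)cc2)c(CO[Si](C)(C)C)c(OS(=O)(=O)C(F)(F)F)c1[Si](C)(C)C | intermediate
7 | 2-(hydroxymethyl)-3-[(4-methoxybenzyl)oxy]-5-methyl-6-(trimethylsilyl)phenyl trifluoromethanesulfonate | Cc1cc(OCc2ccc(OC)cc2)c(CO)c(OS(=O)(=O)C(F)(F)F)c1[Si](C)(C)C | intermediate
8 | methyl 2,4-dihydroxy-3-methylbenzoate | COC(=O)c1ccc(O)c(C)c1O | starting material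
9 | methyl 4-hydroxy-5-methyl-3,6-dioxocyclohexa-1,4-diene-1-carboxylate | COC(=O)C1=CC(=O)C(O)=C(C)C1=O | intermediate
10 | methyl 2,4,5-trihydroxy-3-methylbenzoate | Cc1c(O)c(C(=O)OC)cc(O)c1O | intermediate
11 | methyl 6-formyl-2,4,5-trihydroxy-3-methylbenzoate | Cc1c(O)c(C(=O)OC)c(C=O)c(O)c1O | intermediate
12 | 4,5,7-trihydroxy-6-methylisobenzofuran-1(3H)-one | Cc1c(O)c2c(c(O)c1O)COC2=O | intermediate
13 | 7-hydroxy-6-methylphthalide 4,5-cyclic carbonate | Cc1c(O)c2c(c3OC(=O)Oc13)COC2=O | intermediate
14 | 7-acetoxy-6-methylphthalide 4,5-cyclic carbonate | Cc1c(OC(C)=O)c2c(c3OC(=O)Oc13)COC2=O | intermediate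
15 | (±)-7-acetoxy-3-bromo-6-(bromomethyl)phthalide 4,5-cyclic carbonate | BrCc1c(OC(C)=O)c2c(c3OC(=O)Oc13)C(Br)OC2=O | intermediate
16 | (±)-7-acetoxy-6-(bromomethyl)phthalide 4,5-cyclic carbonate, acetal at position 3 with alcohol 7 | BrCc1c(OC(C)=O)c2c(c3OC(=O)Oc13)C(OCc1c(OCc3ccc(OC)cc3)cc(C)c([Si](C)(C)C)c1OS(=O)(=O)C(F)(F)F)OC2=O | intermediate
17 | (±)-6-(acetoxymethyl)-7-hydroxyphthalide 4,5-cyclic carbonate, acetal at position 3 with alcohol 7 | CC(=O)OCc1c(O)c2c(c3OC(=O)Oc13)C(OCc1c(OCc3ccc(OC)cc3)cc(C)c([Si](C)(C)C)c1OS(=O)(=O)C(F)(F)F)OC2=O | intermediate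
18 | (±)-sodium phenoxide at the ring B ether oxygen, with a six-membered ArO–C(=O)–O–CH2 carbonate on the ring B ester oxygen and an acetate on the ring B phenol oxygen (relay form of 17) | CC(=O)Oc1c2COC(=O)Oc2c([O-])c2c1C(=O)OC2OCc1c(OCc3ccc(OC)cc3)cc(C)c([Si](C)(C)C)c1OS(=O)(=O)C(F)(F)F.[Na+] | intermediate
19 | (±)-aryne derived from 18 by loss of SiMe3 and triflate | CC(=O)Oc1c2COC(=O)Oc2c([O-])c2c1C(=O)OC2OCC1=C(OCc3ccc(OC)cc3)C=C(C)C#C1.[Na+] | intermediate
20 | (±)-tether-bridged depsidone (4-O-PMB; lactol oxygen joined through CH2 to the former formyl carbon of ring A) | CC(=O)OCc1c(O)c2c(c3c1OC(=O)c1c(C)cc(OCc4ccc(OC)cc4)c(C5)c1O3)C(O5)OC2=O | intermediate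
21 | (S)-tether-bridged depsidone | CC(=O)OCc1c(O)c2c(c3c1OC(=O)c1c(C)cc(OCc4ccc(OC)cc4)c(C5)c1O3)[C@@H](O5)OC2=O | intermediate
22 | galbinic acid, (S) at the lactol carbon | CC(=O)OCc1c(O)c2c(c3c1OC(=O)c1c(C)cc(O)c(C=O)c1O3)[C@@H](O)OC2=O | target

**Step count.** 15 steps in total; the longest linear sequence is 11 steps (8 to 22, steps 5–15).

**Steps most likely to fail**

Step 13 (Proposed new method). The aryl anion may be protonated, or the aryne captured intermolecularly or by fluoride, before the seven-membered ring closes. The anion relay may also rest on the ring B phenol oxygen, where slow loss of acetate through an ortho-quinone methide can compete. Fallback with known reactions only, setting out from 7 and returning at 20: the two bonds are made one after the other. Aryne generation from 7 in the presence of iodine (CsF, I2, MeCN) gives [2,3-diiodo-6-[(4-methoxybenzyl)oxy]-4-methylphenyl]methanol F1. Acetal formation with 15 as in step 11 gives the bromomethyl acetal F2, and silver-assisted acetyl migration as in step 12 gives the phenol acetate F3. Cs2CO3 (which sets up the same anion relay), CuI and N,N-dimethylglycine in dioxane at 90 °C then close the diaryl ether at the tether-proximal iodide by intramolecular Ullmann coupling, giving the iodo diaryl ether F4, which holds the six-membered carbonate and the acetate on the ring B phenol oxygen. Iodine–magnesium exchange (iPrMgCl·LiCl, THF, −40 °C) lets the arylmagnesium acylate on the carbonate; the released alkoxide takes the acetyl group and 20 results.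

Step 10. The radical bromination may be uneven (over-bromination of the methyl group, incomplete bromination at position 3), and the 3-bromophthalide may hydrolyse on handling. Fallback setting out from 11 and returning at 15: the lactol oxidation level is taken from the formyl group instead. Acid hydrolysis of 11 (aq. HCl, AcOH, 70 °C) gives 3,4,5,7-tetrahydroxy-6-methylisobenzofuran-1(3H)-one F5; CDI gives its 4,5-cyclic carbonate F6; Ac2O/pyridine gives the 3,7-diacetate F7. One equivalent of NBS then brominates only the methyl group to give the bromomethyl diacetate F8, and Me3SiBr exchanges the 3-acetoxy group for bromide to give 15.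

Step 15. Oxidative removal of the PMB group from the aryl ether may be slow, the long exposure to DDQ and its acidic hydroquinone may over-oxidize the product, and the freed lactol may epimerize. Fallback setting out from 21 and returning at 22: the PMB ether is first cleaved by acidolysis (CF3CO2H, anisole, CH2Cl2, 0 °C) to the free ring A phenol F9. Its ortho hydroxyl makes the bridge CH2 much easier to oxidize, so one equivalent of DDQ in buffered wet CH2Cl2 at 0 °C for a short time should release the aldehyde and the lactol.

Further compounds
F1 | step 13 | [2,3-diiodo-6-[(4-methoxybenzyl)oxy]-4-methylphenyl]methanol | Cc1cc(OCc2ccc(OC)cc2)c(CO)c(I)c1I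
F2 | step 13 | (±)-bromomethyl acetal of 15 with F1 | BrCc1c(OC(C)=O)c2c(c3OC(=O)Oc13)C(OCc1c(OCc3ccc(OC)cc3)cc(C)c(I)c1I)OC2=O
F3 | step 13 | (±)-phenol acetate, diiodo analogue of 17 | CC(=O)OCc1c(O)c2c(c3OC(=O)Oc13)C(OCc1c(OCc3ccc(OC)cc3)cc(C)c(I)c1I)OC2=O
F4 | step 13 | (±)-iodo diaryl ether with six-membered carbonate and acetate on the ring B phenol oxygen | CC(=O)Oc1c2COC(=O)Oc2c2Oc3c(I)c(C)cc(OCc4ccc(OC)cc4)c3COC3OC(=O)c1c32
F5 | step 10 | (±)-3,4,5,7-tetrahydroxy-6-methylisobenzofuran-1(3H)-one | Cc1c(O)c2c(c(O)c1O)C(O)OC2=O
F6 | step 10 | (±)-3,7-dihydroxy-6-methylphthalide 4,5-cyclic carbonate | Cc1c(O)c2c(c3OC(=O)Oc13)C(O)OC2=O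
F7 | step 10 | (±)-3,7-diacetoxy-6-methylphthalide 4,5-cyclic carbonate | Cc1c(OC(C)=O)c2c(c3OC(=O)Oc13)C(OC(C)=O)OC2=O
F8 | step 10 | (±)-3,7-diacetoxy-6-(bromomethyl)phthalide 4,5-cyclic carbonate | BrCc1c(OC(C)=O)c2c(c3OC(=O)Oc13)C(OC(C)=O)OC2=O
F9 | step 15 | (S)-tether-bridged depsidone with free ring A phenol | CC(=O)OCc1c(O)c2c(c3c1OC(=O)c1c(C)cc(O)c(C5)c1O3)[C@@H](O5)OC2=O
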